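**Strategy**

The route rests on the 4-oxygenated 4,5-disubstituted cyclopent-2-enone ring: its ketone oxygen and four ring carbons come from a furan, its α-carbon from a furyl carbinol carbon. The ring is disconnected between the ketone α-carbon (bearing the heptenoate arm) and the quaternary acetoxy carbon. An enantioselective Piancatelli rearrangement makes this bond, both ring stereocentres, the enone and the tertiary oxygen in one operation: the furan is dearomatised, water supplies the tertiary hydroxyl, and a conrotatory 4π electrocyclisation places hydroxyl and side arm trans. The precursor is a flat furylcarbinol carrying the (Z)-octenyl chain at the furan 5-position and an (E)-iodoallyl arm; asymmetric Nozaki–Hiyama–Kishi coupling and double acetylation finish the target.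

Key step: step 5

Remark on the chemistry: the sense of induction of the chiral acid (step 5) and of the chiral chromium ligand (step 6) cannot be predicted with certainty; the antipode written for the acid is a placeholder, and in each step the one that gives the drawn configuration would be chosen in a pilot run. Compounds 9 and 11 are racemic at the carbinol carbon, which step 5 erases. Compounds 1, 3, 7 and 16 are taken as commercial.

**Route**

Step 1
Reactants: 1 (2Z)-oct-2-en-1-ol
Product: 2 (2Z)-1-bromooct-2-ene
Conditions: PBr3 (0.4 equiv), pyridine (cat.), Et2O, −20 to 0 °C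
Reagents that add atoms: phosphorus tribromide, BrP(Br)Br
Why: Bromination of a primary allylic alcohol through its bromophosphite (SN2 by bromide at the primary carbon) should proceed at low temperature without allylic shift, so the Z-olefin is kept.

Step 2
Reactants: 3 2-(furan-2-yl)-1,3-dioxolane; 2 (2Z)-1-bromooct-2-ene
Product: 6 5-[(2Z)-oct-2-en-1-yl]furan-2-carbaldehyde, via 5-lithiofuran acetal 4 (not isolated), via alkylated acetal 5 (not isolated)
Conditions: n-BuLi, THF, −78 to −20 °C; 2, −78 °C to rt; then 2 M aq. HCl, THF, rt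
Reagents that add atoms: water, O
Why: α-Lithiation of the furan at its free 5-position, SN2 alkylation by the primary allylic bromide and acid cleavage of the dioxolane during work-up (lithiation–alkylation–acetal hydrolysis) should give the aldehyde; no stereocentre is formed and the Z-olefin is carried over.

Step 3
Reactants: 6 5-[(2Z)-oct-2-en-1-yl]furan-2-carbaldehyde; 7 3-bromoprop-1-yne
Product: 9 rac-1-{5-[(2Z)-oct-2-en-1-yl]furan-2-yl}but-3-yn-1-ol, via allenylzinc bromide 8 (not isolated)
Conditions: Zn dust, THF/sat. aq. NH4Cl, 0 °C to rt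
Reagents that add atoms: none
Why: Zinc Barbier propargylation, in which the allenylzinc adds through its γ-carbon (SE2′) to give the homopropargylic alcohol; the carbinol centre is deliberately racemic because step 5 erases it.

Step 4
Reactants: 9 rac-1-{5-[(2Z)-oct-2-en-1-yl]furan-2-yl}but-3-yn-1-ol
Product: 11 rac-(3E)-4-iodo-1-{5-[(2Z)-oct-2-en-1-yl]furan-2-yl}but-3-en-1-ol, via bis-zirconated alkenylzirconocene 10 (not isolated)
Conditions: Cp2Zr(H)Cl (2.2 equiv), THF, 0 °C to rt, dark; then I2 (1.05 equiv), −20 °C; aq. Na2S2O3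
Reagents that add atoms: iodine, II
Why: Hydrozirconation–iodination, in which the first equivalent of hydride is consumed by the hydroxyl, syn addition of Zr–H to the terminal alkyne places zirconium at the terminus, and iodinolysis with retention gives the (E)-vinyl iodide; the cis-disubstituted olefin should react far more slowly.

Step 5
Reactants: 11 rac-(3E)-4-iodo-1-{5-[(2Z)-oct-2-en-1-yl]furan-2-yl}but-3-en-1-ol
Product: 15 (4R,5S)-4-hydroxy-5-[(2E)-3-iodoprop-2-en-1-yl]-4-[(2Z)-oct-2-en-1-yl]cyclopent-2-en-1-one, via furfuryl cation 12 (not isolated), via ring hemiketal 13 (not isolated), via hydroxypentadienyl cation 14 (not isolated)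
Conditions: (R)-3,3′-bis(2,4,6-triisopropylphenyl)-1,1′-binaphthyl-2,2′-diyl N-triflylphosphoramide (10 mol %), H2O (10 equiv), PhCF3, 50 °C
Reagents that add atoms: water, O
Why: Proposed new method: the acid ionises the furfuryl alcohol to furanium ion 12, water adds at the octenyl-bearing furan carbon to give hemiketal 13, ring opening gives the 1,4-dihydroxypentadienyl cation 14, and a thermal conrotatory 4π electrocyclisation joins the former carbinol carbon to the former octenyl-bearing furan carbon before proton loss and tautomerisation give the enone. The closest known reaction types are the Piancatelli rearrangement of 5-methyl-2-furylcarbinols under achiral Lewis acids (racemic trans products) and the chiral-Brønsted-acid-catalysed aza-Piancatelli and Nazarov electrocyclisations, so the bond formation is established but its enantioselective form with water on a 5-alkylfuran is not. The cyclopentenone ring is closed in the 4π-conrotatory mode (pentadienyl cation to cyclopentenyl cation), the former furan oxygen ending as the ketone. The relative configuration (hydroxyl trans to the iodoallyl arm, the two carbon chains cis) should follow from conrotation of the cation that carries both the arm and the hydroxyl on its outer positions, and the absolute configuration (4R,5S) from the chiral phosphoramide anion, which is hydrogen-bonded to both hydroxyls of 14 and selects one sense of rotation. The step needs the electrocyclisation to outrun proton loss from the carbon next to the cationic centre (which would give a furyl diene) and ether formation between two carbinols; excess water, the reversibility of ether formation and the known tolerance of allyl-type furylcarbinols in the racemic reaction speak for this, while the Z-olefin and the vinyl iodide are inert to the acid.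

Step 6
Reactants: 15 (4R,5S)-4-hydroxy-5-[(2E)-3-iodoprop-2-en-1-yl]-4-[(2Z)-oct-2-en-1-yl]cyclopent-2-en-1-one; 16 methyl 4-oxobutanoate
Product: 19 methyl (4S,5E)-4-hydroxy-7-{(1S,5R)-5-hydroxy-5-[(2Z)-oct-2-en-1-yl]-2-oxocyclopent-3-en-1-yl}hept-5-enoate, via alkenylchromium dichloride 17 (not isolated), via chromium alkoxide 18 (not isolated)
Conditions: CrCl2 (3 equiv), N-[2-(4-isopropyl-4,5-dihydrooxazol-2-yl)-6-methylphenyl]methanesulfonamide (3.3 equiv, the enantiomer that delivers the (4S) alcohol), Et3N (3.3 equiv), NiCl2 (10 mol %), THF, rt; aq. ethylenediamine work-up at 0 °C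
Reagents that add atoms: none
Why: Asymmetric Nozaki–Hiyama–Kishi coupling, in which zerovalent nickel inserts into the C–I bond with retention of the E geometry, the alkenyl group passes to chromium and adds to the aldehyde only (ketone, enone and ester are spectators); the sulfonamide ligand on chromium sets the new carbinol centre (4S) under reagent control, remote from the ring centres.

Step 7
Reactants: 19 methyl (4S,5E)-4-hydroxy-7-{(1S,5R)-5-hydroxy-5-[(2Z)-oct-2-en-1-yl]-2-oxocyclopent-3-en-1-yl}hept-5-enoate
Product: 20 methyl (4S,5E)-4-(acetyloxy)-7-{(1S,5R)-5-(acetyloxy)-5-[(2Z)-oct-2-en-1-yl]-2-oxocyclopent-3-en-1-yl}hept-5-enoate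
Conditions: Ac2O (6 equiv), Sc(OTf)3 (2 mol %), MeCN, −20 °C
Reagents that add atoms: acetic anhydride, CC(=O)OC(C)=O
Why: Lewis-acid-catalysed acylation should acetylate the secondary and the hindered tertiary hydroxyl without base, which avoids epimerisation next to the ketone and outpaces lactonisation; ionisation at the tertiary carbinol is disfavoured because the cation would be antiaromatic, and no stereocentre is touched.

**Compound list**

1 | (2Z)-oct-2-en-1-ol | CCCCC/C=C\CO | starting material
2 | (2Z)-1-bromooct-2-ene | CCCCC/C=C\CBr | intermediate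
3 | 2-(furan-2-yl)-1,3-dioxolane | C1COC(O1)c1ccco1 | starting material
4 | 2-(5-lithiofuran-2-yl)-1,3-dioxolane | [Li]c1ccc(C2OCCO2)o1 | intermediate (not isolated)
5 | 2-{5-[(2Z)-oct-2-en-1-yl]furan-2-yl}-1,3-dioxolane | CCCCC/C=C\Cc1ccc(C2OCCO2)o1 | intermediate (not isolated)
6 | 5-[(2Z)-oct-2-en-1-yl]furan-2-carbaldehyde | CCCCC/C=C\Cc1ccc(C=O)o1 | intermediate
7 | 3-bromoprop-1-yne (propargyl bromide) | C#CCBr | starting material
8 | propa-1,2-dien-1-ylzinc bromide (allenylzinc bromide) | C=C=C[Zn]Br | intermediate (not isolated)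
9 | rac-1-{5-[(2Z)-oct-2-en-1-yl]furan-2-yl}but-3-yn-1-ol | CCCCC/C=C\Cc1ccc(C(O)CC#C)o1 | intermediate
10 | (E)-alkenyl(chloro)zirconocene of 9 with the oxygen bound to a second chlorozirconocene (cyclopentadienyl rings written as σ-bonded C5H5) | CCCCC/C=C\Cc1ccc(C(C/C=C/[Zr](Cl)(C2C=CC=C2)C2C=CC=C2)O[Zr](Cl)(C2C=CC=C2)C2C=CC=C2)o1 | intermediate (not isolated)
11 | rac-(3E)-4-iodo-1-{5-[(2Z)-oct-2-en-1-yl]furan-2-yl}but-3-en-1-ol | CCCCC/C=C\Cc1ccc(C(O)C/C=C/I)o1 | intermediate
12 | 2-[(3E)-4-iodobut-3-en-1-ylidene]-5-[(2Z)-oct-2-en-1-yl]-2H-furan-1-ium (furfuryl cation) | CCCCC/C=C\CC1=[O+]C(=CC/C=C/I)C=C1 | intermediate (not isolated)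
13 | 5-[(3E)-4-iodobut-3-en-1-ylidene]-2-[(2Z)-oct-2-en-1-yl]-2,5-dihydrofuran-2-ol (ring hemiketal) | CCCCC/C=C\CC1(O)C=CC(=CC/C=C/I)O1 | intermediate (not isolated)
14 | 1,4-dihydroxypentadienyl cation, drawn as the O-protonated (Z)-enedione mono-enol | CCCCC/C=C\CC(=[OH+])/C=C\C(O)=CC/C=C/I | intermediate (not isolated)
15 | (4R,5S)-4-hydroxy-5-[(2E)-3-iodoprop-2-en-1-yl]-4-[(2Z)-oct-2-en-1-yl]cyclopent-2-en-1-one | CCCCC/C=C\C[C@@]1(O)C=CC(=O)[C@H]1C/C=C/I | intermediate
16 | methyl 4-oxobutanoate | COC(=O)CCC=O | starting material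
17 | (E)-alkenylchromium dichloride derived from 15 (trivalent chromium, ligand omitted) | CCCCC/C=C\C[C@@]1(O)C=CC(=O)[C@H]1C/C=C/[Cr](Cl)Cl | intermediate (not isolated)
18 | chromium alkoxide of 19 (trivalent chromium, ligand omitted) | CCCCC/C=C\C[C@@]1(O)C=CC(=O)[C@H]1C/C=C/[C@H](CCC(=O)OC)O[Cr](Cl)Cl | intermediate (not isolated)
19 | methyl (4S,5E)-4-hydroxy-7-{(1S,5R)-5-hydroxy-5-[(2Z)-oct-2-en-1-yl]-2-oxocyclopent-3-en-1-yl}hept-5-enoate | CCCCC/C=C\C[C@@]1(O)C=CC(=O)[C@H]1C/C=C/[C@H](CCC(=O)OC)O | intermediate
20 | methyl (4S,5E)-4-(acetyloxy)-7-{(1S,5R)-5-(acetyloxy)-5-[(2Z)-oct-2-en-1-yl]-2-oxocyclopent-3-en-1-yl}hept-5-enoate | CCCCC/C=C\C[C@@]1(OC(C)=O)C=CC(=O)[C@H]1C/C=C/[C@H](CCC(=O)OC)OC(C)=O | target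

**Step count and risks**

Total step count: 7. Longest linear sequence: 7 steps (1 → 2 → 6 → 9 → 11 → 15 → 19 → 20); compounds 3, 7 and 16 enter as commercial reactants.

Steps most likely to fail:

1. Step 5 (Proposed new method). The chiral ion pair may not control the sense of conrotation, the chiral acid may ionise the secondary alkyl furylcarbinol too slowly, and proton loss from the cation to a furyl diene may compete. Fallback with known chemistry: setting out from 11, the established Lewis-acid Piancatelli protocol for 5-alkyl-2-furylcarbinols (ZnCl2, 1,4-dioxane/H2O, 80 °C) should give the trans-cyclopentenone as a racemate, that is 15 together with its enantiomer (4S,5R)-4-hydroxy-5-[(2E)-3-iodoprop-2-en-1-yl]-4-[(2Z)-oct-2-en-1-yl]cyclopent-2-en-1-one F1. The enantiomers would then be separated by preparative chromatography on a chiral stationary phase (amylose carbamate, supercritical CO2/2-propanol), and the route is rejoined at 15.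

2. Step 6. Reagent control at the new carbinol carbon may be incomplete, the chromium alkoxide may lactonise onto the methyl ester, and the amine may epimerise the carbon next to the ketone. Fallback: setting out from 9, the carbinol centre and the E-olefin are installed on the furan before the ring is made.
   - Silylation (TBSCl, imidazole, DMF) should give the silyl ether F2.
   - Hydroboration with dicyclohexylborane (from BH3·SMe2 and cyclohexene, hexane, 0 °C) should give the (E)-alkenylborane F3, and boron–zinc exchange with Et2Zn at −78 °C the alkenyl(ethyl)zinc F4.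
   - Addition to 16 catalysed by (+)-3-exo-(dimethylamino)isoborneol (5 mol %; the antipode expected to give 4S, otherwise its mirror image) should give the zinc alkoxide F5, which is trapped in the flask with Ac2O as the silyl ether acetate F6.
   - HF·pyridine in THF should remove the silyl group to give the furylcarbinol acetate F7.
   - The Piancatelli rearrangement under the conditions of step 5 should give the hydroxy acetate F8.
   - Acetylation of the remaining tertiary hydroxyl under the conditions of step 7 rejoins the route at 20.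

3. Step 2. Attack at the inner allylic terminus (SN2′), lithium–bromine exchange and Z-to-E drift of the allylic bromide would carry isomers that are hard to remove into every later compound. Fallback: setting out from 3 through 4, alkylation with commercial 1-bromooct-2-yne (CCCCCC#CCBr) should give the alkynyl acetal F9, which the acid work-up converts into the alkynyl aldehyde F10. Semihydrogenation (H2, Pd on CaCO3 poisoned with Pb(OAc)2, quinoline, EtOAc) then sets the Z-olefin by syn addition and rejoins the route at 6; step 1 is then not needed.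

Further compounds
F1 | step 5 | (4S,5R)-4-hydroxy-5-[(2E)-3-iodoprop-2-en-1-yl]-4-[(2Z)-oct-2-en-1-yl]cyclopent-2-en-1-one | CCCCC/C=C\C[C@]1(O)C=CC(=O)[C@@H]1C/C=C/I
F2 | step 6 | rac-tert-butyl(dimethyl)[(1-{5-[(2Z)-oct-2-en-1-yl]furan-2-yl}but-3-yn-1-yl)oxy]silane | CCCCC/C=C\Cc1ccc(C(CC#C)O[Si](C)(C)C(C)(C)C)o1
F3 | step 6 | [(1E)-4-{[tert-butyl(dimethyl)silyl]oxy}-4-{5-[(2Z)-oct-2-en-1-yl]furan-2-yl}but-1-en-1-yl]dicyclohexylborane | CCCCC/C=C\Cc1ccc(C(C/C=C/B(C2CCCCC2)C2CCCCC2)O[Si](C)(C)C(C)(C)C)o1
F4 | step 6 | [(1E)-4-{[tert-butyl(dimethyl)silyl]oxy}-4-{5-[(2Z)-oct-2-en-1-yl]furan-2-yl}but-1-en-1-yl](ethyl)zinc | CCCCC/C=C\Cc1ccc(C(C/C=C/[Zn]CC)O[Si](C)(C)C(C)(C)C)o1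
F5 | step 6 | ethylzinc alkoxide of methyl (4S,5E)-8-{[tert-butyl(dimethyl)silyl]oxy}-4-hydroxy-8-{5-[(2Z)-oct-2-en-1-yl]furan-2-yl}oct-5-enoate | CCCCC/C=C\Cc1ccc(C(C/C=C/[C@H](CCC(=O)OC)O[Zn]CC)O[Si](C)(C)C(C)(C)C)o1
F6 | step 6 | methyl (4S,5E)-4-(acetyloxy)-8-{[tert-butyl(dimethyl)silyl]oxy}-8-{5-[(2Z)-oct-2-en-1-yl]furan-2-yl}oct-5-enoate (both epimers at the silyloxy carbon) | CCCCC/C=C\Cc1ccc(C(C/C=C/[C@H](CCC(=O)OC)OC(C)=O)O[Si](C)(C)C(C)(C)C)o1
F7 | step 6 | methyl (4S,5E)-4-(acetyloxy)-8-hydroxy-8-{5-[(2Z)-oct-2-en-1-yl]furan-2-yl}oct-5-enoate (both epimers at the carbinol carbon) | CCCCC/C=C\Cc1ccc(C(O)C/C=C/[C@H](CCC(=O)OC)OC(C)=O)o1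
F8 | step 6 | methyl (4S,5E)-4-(acetyloxy)-7-{(1S,5R)-5-hydroxy-5-[(2Z)-oct-2-en-1-yl]-2-oxocyclopent-3-en-1-yl}hept-5-enoate | CCCCC/C=C\C[C@@]1(O)C=CC(=O)[C@H]1C/C=C/[C@H](CCC(=O)OC)OC(C)=O
F9 | step 2 | 2-[5-(oct-2-yn-1-yl)furan-2-yl]-1,3-dioxolane | CCCCCC#CCc1ccc(C2OCCO2)o1
F10 | step 2 | 5-(oct-2-yn-1-yl)furan-2-carbaldehyde | CCCCCC#CCc1ccc(C=O)o1
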